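**Plan**

- Retrosynthesis: the phenolic O–Si bond of a protected precursor is cut first (protecting group only). The single skeletal cut is the aryl C–CH2 bond, which leads back to a 4-silyloxyiodobenzene and the vinyl ester of docosanoic acid, whose O–vinyl bond is traced to vinyl acetate.
- The cut rests on one feature: the benzene ring sits on the carbon beta to the ester oxygen (Ar–CH2–CH2–O–C(=O)R), the linear pattern left when an aryl radical adds to the CH2 terminus of an O-vinyl ester.
- Forward: 4-iodophenol 1 is silylated to 2; docosanoic acid 3 is vinylated with vinyl acetate 4 to vinyl docosanoate 5; 2 and 5 are joined through the aryl–CH2 bond to give 6; desilylation gives the target 7.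
- The chain is joined in one C–C bond formation, no ring is made, and the target has no stereocentre or double-bond geometry, so no stereocontrol is needed.

Key step: step 3

**Route**

Step 1
Reactants: 1 4-iodophenol
Product: 2 tert-butyl(4-iodophenoxy)dimethylsilane
Conditions: TBSCl (1.1 equiv), imidazole (2.2 equiv), DMF, 0 °C to rt
Reagents that add atoms: tert-butyldimethylsilyl chloride, CC(C)(C)[Si](C)(C)Cl
Why: Imidazole-promoted O-silylation of a phenol is fast and clean, leaves the aryl iodide untouched, and masks the phenol so that it can neither be acylated by the vinyl ester nor quench radicals in the key step.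

Step 2
Reactants: 3 docosanoic acid; 4 vinyl acetate
Product: 5 vinyl docosanoate
Conditions: Pd(OAc)2 (5 mol%), KOH (10 mol%), vinyl acetate (large excess)/THF, 40 °C
Reagents that add atoms: none
Why: Transvinylation (vinyl interchange) catalysed by divalent palladium proceeds by oxypalladation of vinyl acetate with the fatty carboxylate and beta-acetate elimination, and the large excess of vinyl acetate pushes the equilibrium to the long-chain vinyl ester, so the acyl–oxygen bond is in place before any alcohol or phenol is present.

Step 3
Reactants: 2 tert-butyl(4-iodophenoxy)dimethylsilane (2 equiv); 5 vinyl docosanoate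
Product: 6 2-[4-(tert-butyldimethylsilyloxy)phenyl]ethyl docosanoate
Conditions: 10-phenylphenothiazine (5 mol%), cyclohexanethiol (10 mol%), HCO2Na (3 equiv), degassed DMSO/t-BuOH/H2O, 400 nm LEDs, 35 °C
Reagents that add atoms: none
Why: Photoexcited 10-phenylphenothiazine should transfer an electron to aryl iodide 2, whose radical anion expels iodide to give the 4-silyloxyphenyl sigma radical; this adds to the unsubstituted CH2 terminus of vinyl ester 5, and the nucleophilic alpha-acyloxy radical so formed takes a hydrogen atom from cyclohexanethiol in a polarity-matched step. The thiyl radical is returned to thiol by formate, and the CO2 radical anion released reduces the phenothiazine radical cation (or a further molecule of 2), which closes the cycle. The closest known reaction type is the photoredox anti-Markovnikov hydroarylation of heteroatom-substituted terminal alkenes (N-vinyl carbamates, enol ethers) by aryl and heteroaryl radicals with thiol hydrogen-atom-transfer co-catalysis, a reductive Giese-type addition; addition of aryl radicals to enol acetates is itself established in Meerwein-type arylations, so the fatty vinyl ester differs only in its acyl chain. No ring closes and no stereocentre forms. The step needs linear regioselectivity, secured by attack at the unhindered terminal carbon to give the oxygen-stabilised secondary radical, and it needs one addition followed by hydrogen transfer, secured by a thiol loading low enough that the aryl radical adds before it is reduced yet reactive enough toward the alpha-acyloxy radical to outrun telomerisation of 5. The aryl silyl ether and the alkyl ester should be spectators in this near-neutral medium, and the excess of 2 ends as a volatile, easily removed arene.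

Step 4
Reactants: 6 2-[4-(tert-butyldimethylsilyloxy)phenyl]ethyl docosanoate
Product: 7 2-(4-hydroxyphenyl)ethyl docosanoate
Conditions: KHF2 (2.5 equiv), MeOH/THF, rt
Reagents that add atoms: none
Why: Fluoride-mediated desilylation with KHF2 in methanol is selective for phenolic tert-butyldimethylsilyl ethers, because phenoxide leaves readily from pentacoordinate silicon, while the weakly acidic, non-nucleophilic medium should leave the alkyl ester intact.

**Compound list**

1 | 4-iodophenol | Oc1ccc(I)cc1 | starting material
2 | tert-butyl(4-iodophenoxy)dimethylsilane | CC(C)(C)[Si](C)(C)Oc1ccc(I)cc1 | intermediate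
3 | docosanoic acid | CCCCCCCCCCCCCCCCCCCCCC(=O)O | starting material
4 | vinyl acetate | CC(=O)OC=C | starting material
5 | vinyl docosanoate | CCCCCCCCCCCCCCCCCCCCCC(=O)OC=C | intermediate
6 | 2-[4-(tert-butyldimethylsilyloxy)phenyl]ethyl docosanoate | CCCCCCCCCCCCCCCCCCCCCC(=O)OCCc1ccc(O[Si](C)(C)C(C)(C)C)cc1 | intermediate
7 | 2-(4-hydroxyphenyl)ethyl docosanoate | CCCCCCCCCCCCCCCCCCCCCC(=O)OCCc1ccc(O)cc1 | target

**Summary**

Total step count: 4. Longest linear sequence: 3 steps (1 → 2 → 6 → 7, or 3 → 5 → 6 → 7).

**Steps most likely to fail**

Step 3. The aryl radical may be reduced before it adds (hydrodeiodination by thiol or solvent). The thiol may be consumed by thiol-ene addition to the vinyl ester. The waxy acceptor may telomerise or fall out of the polar medium. Fallback, from 2 back to 6: the same aryl–CH2 bond would be made by polar chemistry. Iodine–magnesium exchange on 2 with i-PrMgCl·LiCl in THF and opening of ethylene oxide by the aryl Grignard reagent (CuBr·SMe2 catalysis) should give 2-[4-(tert-butyldimethylsilyloxy)phenyl]ethanol F1. Steglich esterification of F1 with acid 3 (EDC·HCl, DMAP, CH2Cl2) would then deliver 6.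

Step 2. The vinyl interchange may stall as the catalyst is reduced to palladium metal, or stop at an unfavourable equilibrium because the fatty acid dissolves poorly in vinyl acetate. Fallback, from 3 back to 5: the vinyl group would be unveiled by selenoxide elimination instead of being transferred. 2-(Phenylselanyl)ethanol F2 (from PhSeSePh, NaBH4 and 2-bromoethanol) would be esterified with 3 (EDC·HCl, DMAP) to 2-(phenylselanyl)ethyl docosanoate F3. Oxidation with H2O2 in THF at 0 °C would give the selenoxide 2-(benzeneseleninyl)ethyl docosanoate F4, which on warming in toluene with i-Pr2NH should undergo syn-elimination to 5.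

Step 4. Desilylation may be slow because the long-chain ester is poorly soluble in methanol, and forcing it may start methanolysis of the ester. Fallback, from 1 back to 7: the phenol would carry a benzyl group, removed without any nucleophile. Benzylation of 1 (BnBr, K2CO3, acetone) should give 1-(benzyloxy)-4-iodobenzene F5. The hydroarylation of step 3 applied to F5 and 5 would give 2-[4-(benzyloxy)phenyl]ethyl docosanoate F6. Hydrogenolysis (H2, Pd/C, EtOAc/THF, rt) would release 7; the homobenzylic alkyl ester is not cleaved under these conditions.

Further compounds
F1 | step 3 | 2-[4-(tert-butyldimethylsilyloxy)phenyl]ethanol | OCCc1ccc(O[Si](C)(C)C(C)(C)C)cc1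
F2 | step 2 | 2-(phenylselanyl)ethanol | OCC[Se]c1ccccc1
F3 | step 2 | 2-(phenylselanyl)ethyl docosanoate | CCCCCCCCCCCCCCCCCCCCCC(=O)OCC[Se]c1ccccc1
F4 | step 2 | 2-(benzeneseleninyl)ethyl docosanoate | CCCCCCCCCCCCCCCCCCCCCC(=O)OCC[Se](=O)c1ccccc1
F5 | step 4 | 1-(benzyloxy)-4-iodobenzene | Ic1ccc(OCc2ccccc2)cc1
F6 | step 4 | 2-[4-(benzyloxy)phenyl]ethyl docosanoate | CCCCCCCCCCCCCCCCCCCCCC(=O)OCCc1ccc(OCc2ccccc2)cc1
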